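## Analysis of the target

The target is an N-acylated 3-aminobicyclo[3.3.1]nonan-9-one. The core is numbered here C1 (bridgehead carbinol), C2 (CH2), C3 (CH–N), C4 (CH–OH), C5 (bridgehead CH), C6 (CH–OH), C7 and C8 (epoxide carbons, C8 on C1) and C9 (ketone). Ring A is C1, C2, C3, C4, C5, C9 and ring B is C1, C8, C7, C6, C5, C9. Seven stereocenters (1S,3S,4R,5S,6S,7S,8S in this numbering) sit on nine ring carbons, and only the C2 methylene interrupts them. The nitrogen on C3 is equatorial on ring A and cis to the C1 oxygen. The C4 and C6 hydroxyls are axial on rings A and B, and the epoxide oxygen, the C6 hydroxyl and the C1 hydroxyl all lie on the exo face of ring B. The sensitive groups are the tertiary α-ketol (C1/C9), two β-hydroxy ketone units through C5, an epoxide next to the ketol, an electrophilic enamide and a side-chain ketone. The difficulty is to set this dense, base- and acid-sensitive array on a bridged bicycle whose second ring can only close from a ring A conformer with both arms axial. The plan rests on one feature: the C1 oxygen and the C3 nitrogen are cis-1,3 on ring A across the bare C2 methylene, which is what N–O cleavage of an isoxazolidine spanning C1 and C3 leaves behind.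

## Retrosynthetic reasoning

**38 to 37 (C7–O and C8–O).** The epoxide is the most electrophilic group of the target and is therefore made last. In alkene 37 the C6 hydroxyl (pseudoaxial), the C1 hydroxyl and the open exo face of the bicycle all point an oxidant to the same side. The forward step must epoxidise the ring alkene only and leave the electron-poor enamide alone.

**37 to 36 to 35 (C7=C8).** Ring B is opened at the alkene to the monocyclic diene 35, which carries a vinyl group on C1 and on C6. This cut removes the bicycle and leaves a cyclohexanone whose stereocenters can be set without strain. The forward metathesis has to pass through the ring A chair in which both alkenyl arms are axial. The silyl ethers of 36 are removed only once C5 is a bridgehead and its β-hydroxy ketones can no longer eliminate or undergo retro-aldol cleavage.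

**35 to 27 and 33 (amide C–N).** The side chain is attached as the complete acid 33, so no alkene geometry has to be set on the core. Acid 33 is cut at C2=C3 into enone 31 and acrylic acid 32 (cross-metathesis), and 31 at its ketone into nitrile 28 and Grignard reagent 29.

**27 to 26 to 25 (N–benzyl and N–O).** The primary amine comes from oxidative loss of the 4-methoxybenzyl group of 26, and 26 from reductive cleavage of the N–O bond of isoxazolidine 25. That cleavage frees the C1 hydroxyl and the C3 amine together and lets ring A flip.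

**25 to 23 (the two vinyl groups).** Both vinyl groups are carried through the cycloaddition as 2-(phenylsulfanyl)ethyl arms and released by sulfoxide elimination. There are two reasons for masking them. A vinyl on C1 would make the dipolarophile a cross-conjugated dienone. A vinyl on C6 would be a second dipolarophile at the same tether length as the enone and would close a cyclopentane in the fused mode. With thioether arms the enone is the only alkene in nitrone 22.

**23 to 22 to 20 and 21 (C2–C3 and C1–O, key step).** The isoxazolidine is cut back to the open-chain nitrone 22, made from aldehyde 20 and hydroxylamine 21. This one disconnection removes ring A, the C1 and C3 stereocenters and both heteroatom bonds. What remains is an acyclic chain with only C4, C5 and C6 stereogenic, all three within reach of aldol chemistry. The forward step needs bridged regiochemistry and one alkene face.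

**20 to 19 to 18 to 14 and 17 (C9–C1).** The aldehyde is carried as a primary silyl ether until the step before condensation (19, 18). The enone is cut between C9 and C1 into Weinreb amide 14 and alkenyllithium 17, which comes from bromide 16 and alcohol 15. This cut is convergent and puts the 1,1-disubstituted alkene in place without any olefination next to the sensitive β-silyloxy carbonyl.

**14 to 13 to 12 to 7 and 10 (C5–C6).** C5 carries the carbonyl between two carbinols, and both carbinols are syn to their neighbour in the aldol sense. The C5–C6 bond is therefore made by an auxiliary-controlled syn aldol of imide 7 with aldehyde 10, which sets C5 and C6 in one step. Aldehyde 10 is the conjugate adduct of acrolein 8 and thiophenol 9.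

**7 to 4 and 5; 4 to 3 to 2 to 1.** The acyl group of 7 holds C9, C5, C4 and C3. Its only stereocenter, C4, is taken from dimethyl (R)-malate 1 by reduction of the ester next to the hydroxyl (2), silylation (3) and saponification (4). C3 stays at the alcohol oxidation level until step 12, so no acetal has to be hydrolysed next to a silyl ether.

## Alternatives that were turned down

**Alternative 1:** The disconnection cuts both C4–C5 and C5–C6 at C5 and leads to the open-chain methyl ketone A1, which carries an α-amino aldehyde arm and an epoxy aldehyde arm on the quaternary C1. In the forward step, soft enolisation of A1 lets C5 add to the C4 aldehyde (ring A) and then to the C6 aldehyde (ring B) to give bicycle A2. In its favour, two rings, two C–C bonds and three stereocenters arise in one operation, the nitrogen is already a carbamate and the epoxide is already present. After its key step it is shorter than the chosen route, and it avoids N-dealkylation altogether. Against it, A1 holds an epimerisable α-amino aldehyde, an epoxy aldehyde and a fully substituted C1 that must be made enantiopure beforehand. The cascade must choose the C4 aldehyde first, and both new carbinols must come out axial, the less stable arrangement, under conditions where aldols reverse. After the first closure C5 is an enolisable carbon flanked by a β-hydroxyl, so dehydration competes with the second, strained closure. The chosen strategy sets C4, C5 and C6 by an auxiliary aldol on an open chain and asks its key step only for C1 and C3 under neutral heating. It pays for this with a longer linear sequence.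

**Alternative 2:** The disconnection cuts C5–C6 of ring B and leads to the branched 5-enopyranoside A3. In the forward step a catalytic divalent mercury salt hydrates the enol ether, and the mercury enolate at C5 adds to the unmasked C6 aldehyde to give cyclohexanone A4. In its favour, the sugar supplies C1, C7 and C8 enantiopure, and the carbocyclisation is a dependable reaction class. On drawing three stereocenters from the chiral pool it is stronger than the chosen route, which takes one from the pool and two from an auxiliary. Against it, A3 needs a tertiary allyl carbinol and an anhydro ring on a pyranoside, which takes many steps, and both must survive a Lewis-acidic metal. Nothing favours the axial C6 carbinol, and β-hydroxy ketones of this kind lose water easily. Ring A is still entirely missing in A4: C4 is not present, and C3–N, C4–OH and the C4–C5 bond would have to be built with three stereocenters onto a base-sensitive epoxy ketol. The chosen route makes the epoxide last and fixes the ring A stereocenters before any ring exists.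

**Alternative 3:** The disconnection cuts C9–C5 and uses a temporary N–C9 bond in lactam A5. In the forward step the ester enolate at C5 attacks the carbamate-activated lactam carbonyl, the N–C9 bond breaks, and ring A closes as β-keto ester A6. In its favour, C3 comes from an amino acid, the closure is irreversible, and the nitrogen emerges as a carbamate. On nitrogen handling it is stronger than the chosen route, which must remove a benzyl-type group oxidatively. Against it, the quaternary C1 must be set by two successive substitutions α to the lactam carbonyl under weak 1,3-control from C3, and the enolate must then attack a carbonyl flanked by that fully substituted carbon. In A6, C5 is the acidic carbon of a β-keto ester, so its configuration is not held and the C4 silyloxy group can be eliminated. C6 is only an ester carbon, so ring B still needs C6, C7 and C8 to be set. The chosen route delivers C1 and C3 together from one concerted event and carries C5 with its configuration fixed by the aldol.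

Key step: step 13

Remarks before the steps:
- Bicyclic compounds 36–38 are named with the core numbering of the analysis. Descriptors in all names follow from the SMILES in the compound list.
- Abbreviations: TBS = tert-butyldimethylsilyl, TBSO = tert-butyldimethylsilyloxy, PMB = 4-methoxybenzyl, DMP = Dess–Martin periodinane, IBX = 2-iodoxybenzoic acid.
- Aldehyde 10 is prepared in step 5 so that only common starting materials are needed.

## Route

Step 1
Reactants: 1 dimethyl (R)-malate
Product: 2 methyl (3R)-3,4-dihydroxybutanoate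
Conditions: BH3·SMe2, NaBH4 (cat.), THF, 0 °C → rt; MeOH quench
Reagents that add atoms: none
Why: Chelation-directed borane reduction: the alkoxyborane formed at the free hydroxyl delivers hydride only to the neighbouring ester, and the stereocenter (future C4) is not touched.

Step 2
Reactants: 2 methyl (3R)-3,4-dihydroxybutanoate
Product: 3 methyl (3R)-3,4-bis(TBSO)butanoate
Conditions: TBSCl, imidazole, DMF, rt
Reagents that add atoms: TBSCl, CC(C)(C)[Si](C)(C)Cl
Why: Standard silylation of both hydroxyls, run directly so that the diol ester has no time to lactonise.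

Step 3
Reactants: 3 methyl (3R)-3,4-bis(TBSO)butanoate
Product: 4 (3R)-3,4-bis(TBSO)butanoic acid
Conditions: LiOH, THF/MeOH/H2O, 0 °C → rt; dilute HCl to pH 4 at 0 °C
Reagents that add atoms: LiOH (its hydroxide oxygen becomes the acid OH), [Li+].[OH-]
Why: Saponification of a methyl ester; TBS ethers tolerate cold aqueous LiOH and a silyloxy group is a poor leaving group for β-elimination under these conditions.

Step 4
Reactants: 4 (3R)-3,4-bis(TBSO)butanoic acid; 5 (4S)-4-benzyloxazolidin-2-one
Product: 7 (4S)-4-benzyl-3-[(3R)-3,4-bis(TBSO)butanoyl]oxazolidin-2-one, via mixed pivalic anhydride 6 (not isolated)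
Conditions: PivCl, Et3N, THF, −20 °C; then 5, LiCl, −20 °C → rt
Reagents that add atoms: none
Why: N-Acylation of the auxiliary through the mixed anhydride, which is attacked at its less hindered carbonyl; no strong base is needed.

Step 5
Reactants: 8 acrolein; 9 thiophenol
Product: 10 3-(phenylsulfanyl)propanal
Conditions: Et3N (cat.), CH2Cl2, 0 °C
Reagents that add atoms: none
Why: Conjugate addition of a thiol to an enal; the product is a saturated aldehyde that carries the future C7 vinyl group in masked form.

Step 6
Reactants: 7 (4S)-4-benzyl-3-[(3R)-3,4-bis(TBSO)butanoyl]oxazolidin-2-one; 10 3-(phenylsulfanyl)propanal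
Product: 12 (4S)-4-benzyl-3-[(2R,3R)-2-[(1R)-1,2-bis(TBSO)ethyl]-3-hydroxy-5-(phenylsulfanyl)pentanoyl]oxazolidin-2-one, via boron (Z)-enolate 11 (not isolated)
Conditions: Bu2BOTf, i-Pr2NEt, CH2Cl2, 0 °C; then 10, −78 → 0 °C; pH 7 buffer/MeOH, no peroxide
Reagents that add atoms: none
Why: Evans syn aldol: the (Z)-boron enolate reacts through a Zimmerman–Traxler chair on the face away from the benzyl group, which sets C5 and C6 (syn to each other, sense fixed by the auxiliary). A covalent boron enolate tolerates the β-silyloxy group, and the peroxide-free work-up spares the thioether.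

Step 7
Reactants: 12 (4S)-4-benzyl-3-[(2R,3R)-2-[(1R)-1,2-bis(TBSO)ethyl]-3-hydroxy-5-(phenylsulfanyl)pentanoyl]oxazolidin-2-one
Product: 13 (2R,3R)-2-[(1R)-1,2-bis(TBSO)ethyl]-3-hydroxy-N-methoxy-N-methyl-5-(phenylsulfanyl)pentanamide
Conditions: MeNH(OMe)·HCl, AlMe3, THF, −20 → 0 °C
Reagents that add atoms: N,O-dimethylhydroxylamine hydrochloride, CNOC.Cl
Why: Transamination of an aldol imide to the Weinreb amide; the aluminium alkoxide of the free C6 hydroxyl directs the amide reagent to the exocyclic carbonyl, and auxiliary 5 is recovered.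

Step 8
Reactants: 13 (2R,3R)-2-[(1R)-1,2-bis(TBSO)ethyl]-3-hydroxy-N-methoxy-N-methyl-5-(phenylsulfanyl)pentanamide
Product: 14 (2R,3R)-2-[(1R)-1,2-bis(TBSO)ethyl]-3-(TBSO)-N-methoxy-N-methyl-5-(phenylsulfanyl)pentanamide
Conditions: TBSOTf, 2,6-lutidine, CH2Cl2, −78 → 0 °C
Reagents that add atoms: TBSOTf, CC(C)(C)[Si](C)(C)OS(=O)(=O)C(F)(F)F
Why: Silylation of a hindered secondary alcohol with the silyl triflate; it blocks retro-aldol cleavage and removes the acidic proton before the organolithium step.

Step 9
Reactants: 15 3-bromobut-3-en-1-ol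
Product: 16 [(3-bromobut-3-en-1-yl)sulfanyl]benzene
Conditions: PhSSPh, PBu3, THF, rt
Reagents that add atoms: diphenyl disulfide, c1ccc(SSc2ccccc2)cc1
Why: Phosphine–disulfide thioetherification of a primary alcohol (substitution at the alkoxyphosphonium carbon by thiolate); the vinyl bromide is inert.

Step 10
Reactants: 16 [(3-bromobut-3-en-1-yl)sulfanyl]benzene; 14 (2R,3R)-2-[(1R)-1,2-bis(TBSO)ethyl]-3-(TBSO)-N-methoxy-N-methyl-5-(phenylsulfanyl)pentanamide
Product: 18 (4R,5R)-4-[(1R)-1,2-bis(TBSO)ethyl]-5-(TBSO)-7-(phenylsulfanyl)-2-[2-(phenylsulfanyl)ethyl]hept-1-en-3-one, via alkenyllithium 17 (not isolated)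
Conditions: 16, t-BuLi (2 equiv), Et2O, −78 °C; then 14, THF, −78 → −20 °C; aq NH4Cl
Reagents that add atoms: none
Why: Bromine–lithium exchange followed by Weinreb ketone synthesis; the chelated tetrahedral adduct holds until work-up, so the enone forms only after the nucleophile is gone. The low temperature limits deprotonation at C5.

Step 11
Reactants: 18 (4R,5R)-4-[(1R)-1,2-bis(TBSO)ethyl]-5-(TBSO)-7-(phenylsulfanyl)-2-[2-(phenylsulfanyl)ethyl]hept-1-en-3-one
Product: 19 (4R,5R)-5-(TBSO)-4-[(1R)-1-(TBSO)-2-hydroxyethyl]-7-(phenylsulfanyl)-2-[2-(phenylsulfanyl)ethyl]hept-1-en-3-one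
Conditions: HF·pyridine, pyridine, THF, 0 °C
Reagents that add atoms: none
Why: Selective desilylation: the unhindered primary TBS ether is cleaved by buffered HF·pyridine well before the two secondary ones, and the medium is too mild to epimerise C5.

Step 12
Reactants: 19 (4R,5R)-5-(TBSO)-4-[(1R)-1-(TBSO)-2-hydroxyethyl]-7-(phenylsulfanyl)-2-[2-(phenylsulfanyl)ethyl]hept-1-en-3-one
Product: 20 (2R,3R)-2-(TBSO)-3-[(1R)-1-(TBSO)-3-(phenylsulfanyl)propyl]-5-methylidene-4-oxo-7-(phenylsulfanyl)heptanal
Conditions: DMP, NaHCO3, CH2Cl2, 0 °C → rt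
Reagents that add atoms: none
Why: Dess–Martin oxidation under buffered, near-neutral conditions gives the α-silyloxy aldehyde without epimerisation at C4; alcohols are oxidised much faster than aryl thioethers. The aldehyde is used at once.

Step 13
Reactants: 20 (2R,3R)-2-(TBSO)-3-[(1R)-1-(TBSO)-3-(phenylsulfanyl)propyl]-5-methylidene-4-oxo-7-(phenylsulfanyl)heptanal; 21 N-(4-methoxybenzyl)hydroxylamine
Product: 23 (1S,2R,3R,5S)-2-(TBSO)-3-[(1R)-1-(TBSO)-3-(phenylsulfanyl)propyl]-7-(4-methoxybenzyl)-5-[2-(phenylsulfanyl)ethyl]-6-oxa-7-azabicyclo[3.2.1]octan-4-one, via (Z)-nitrone 22 (not isolated)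
Conditions: 21, MgSO4, CH2Cl2, 0 °C → rt; then toluene, 80 °C
Reagents that add atoms: none
Why: Condensation of 20 with 21 gives the (Z)-aldonitrone 22, and this 1,3-dipole adds suprafacially, in a concerted but asynchronous [3+2] cycloaddition, across the C1=C2 alkene of the α-methylene ketone. The closest known reaction type is the intramolecular nitrone–alkene cycloaddition of C-(pent-4-enyl) nitrones, which turns from the fused to the bridged mode when the inner alkene carbon is substituted. Ring A (C1, C2, C3, C4, C5, C9) closes through the new C2–C3 bond with both alkene carbons inside the ring (endo with respect to the alkene), and the isoxazolidine (C1, C2, C3, N, O) closes through C1–O in the same event, so that N–O spans C3 and C1 as a 1,3-diaxial bridge of a chair. C3 and C1 are set together: the bridge forces them cis, and their sense relative to C4 and C5 follows from the chair transition state with the C4 silyloxy group and the C5 arm equatorial, since the other face would put both axial and push the C5 arm against the forming bridge. The step needs bridged regiochemistry (carbon to C2, oxygen to C1): the fused mode would have to make a quaternary C–C bond at C1, and the enone polarisation sends the nitrone carbon to the β-methylene carbon as in additions to 2-substituted acrylic systems. It also needs the enone to be the only dipolarophile, which is why the future C7 vinyl group is present as a thioether arm: a free vinyl on C6 would sit at the same tether length and close a cyclopentane in the fused mode. Condensation at the aldehyde is faster than conjugate addition of the hydroxylamine to the α-substituted enone, and the neutral conditions leave the β-silyloxy ketone and the thioethers untouched.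

Step 14
Reactants: 23 (1S,2R,3R,5S)-2-(TBSO)-3-[(1R)-1-(TBSO)-3-(phenylsulfanyl)propyl]-7-(4-methoxybenzyl)-5-[2-(phenylsulfanyl)ethyl]-6-oxa-7-azabicyclo[3.2.1]octan-4-one
Product: 25 (1S,2R,3R,5S)-2-(TBSO)-3-[(1R)-1-(TBSO)prop-2-en-1-yl]-5-ethenyl-7-(4-methoxybenzyl)-6-oxa-7-azabicyclo[3.2.1]octan-4-one, via bis-sulfoxide 24 (not isolated)
Conditions: NaIO4, MeOH/THF/H2O, 0 °C → rt; then NaHCO3, toluene, 110 °C
Reagents that add atoms: none
Why: Periodate oxidises both thioethers to sulfoxides without going on to sulfones or touching the weakly nucleophilic isoxazolidine nitrogen, and each alkyl phenyl sulfoxide then undergoes thermal syn-elimination. The only β-hydrogens are on C8 and C7, so only the two terminal alkenes can form.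

Step 15
Reactants: 25 (1S,2R,3R,5S)-2-(TBSO)-3-[(1R)-1-(TBSO)prop-2-en-1-yl]-5-ethenyl-7-(4-methoxybenzyl)-6-oxa-7-azabicyclo[3.2.1]octan-4-one
Product: 26 (2S,4S,5R,6R)-2-ethenyl-2-hydroxy-4-[(4-methoxybenzyl)amino]-5-(TBSO)-6-[(1R)-1-(TBSO)prop-2-en-1-yl]cyclohexan-1-one
Conditions: Zn, AcOH/THF/H2O, rt
Reagents that add atoms: none
Why: Dissolving-metal cleavage of the weak N–O bond, as used to turn isoxazolidines into 1,3-amino alcohols and α-aminooxy ketones into α-ketols; at room temperature it is faster than reductive loss of the α-oxygen. Alkenes and silyl ethers are inert, and no stereocenter is touched.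

Step 16
Reactants: 26 (2S,4S,5R,6R)-2-ethenyl-2-hydroxy-4-[(4-methoxybenzyl)amino]-5-(TBSO)-6-[(1R)-1-(TBSO)prop-2-en-1-yl]cyclohexan-1-one
Product: 27 (2S,4S,5R,6R)-4-amino-2-ethenyl-2-hydroxy-5-(TBSO)-6-[(1R)-1-(TBSO)prop-2-en-1-yl]cyclohexan-1-one
Conditions: (NH4)2Ce(NO3)6, MeCN/H2O, 0 °C; NaHCO3 work-up
Reagents that add atoms: none
Why: Oxidative N-debenzylation: tetravalent cerium oxidises the electron-rich benzylamine to the benzylic iminium ion, which is hydrolysed by water. The primary amine is protonated in the acidic medium and so protected from further oxidation.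

Step 17
Reactants: 28 hex-5-enenitrile; 29 pentylmagnesium bromide
Product: 31 undec-1-en-6-one, via magnesium ketimine 30 (not isolated)
Conditions: Et2O, 0 °C → reflux; then aq HCl, rt
Reagents that add atoms: water, O
Why: Grignard addition to a nitrile stops at the metalloimine, which is hydrolysed to the ketone on acidic work-up, so no tertiary alcohol can form.

Step 18
Reactants: 31 undec-1-en-6-one; 32 acrylic acid
Product: 33 (2E)-7-oxododec-2-enoic acid
Conditions: second-generation Hoveyda–Grubbs catalyst, CH2Cl2, 40 °C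
Reagents that add atoms: none
Why: Cross-metathesis of a terminal alkene with excess acrylic acid; the electron-poor partner does not homodimerise readily and the conjugated product forms as the E isomer.

Step 19
Reactants: 27 (2S,4S,5R,6R)-4-amino-2-ethenyl-2-hydroxy-5-(TBSO)-6-[(1R)-1-(TBSO)prop-2-en-1-yl]cyclohexan-1-one; 33 (2E)-7-oxododec-2-enoic acid
Product: 35 (2E)-N-[(1S,2R,3R,5S)-2-(TBSO)-3-[(1R)-1-(TBSO)prop-2-en-1-yl]-5-ethenyl-5-hydroxy-4-oxocyclohexyl]-7-oxododec-2-enamide, via benzotriazolyl ester 34 (not isolated)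
Conditions: EDC·HCl, HOBt, i-Pr2NEt, CH2Cl2, 0 °C → rt
Reagents that add atoms: none
Why: Carbodiimide amide coupling through the active ester; the primary amine is far more nucleophilic than the tertiary C1 hydroxyl, and the mild base does not enolise the ketone.

Step 20
Reactants: 35 (2E)-N-[(1S,2R,3R,5S)-2-(TBSO)-3-[(1R)-1-(TBSO)prop-2-en-1-yl]-5-ethenyl-5-hydroxy-4-oxocyclohexyl]-7-oxododec-2-enamide
Product: 36 (2E)-N-[(1S,3S,4R,5R,6R)-4,6-bis(TBSO)-1-hydroxy-9-oxobicyclo[3.3.1]non-7-en-3-yl]-7-oxododec-2-enamide
Conditions: second-generation Hoveyda–Grubbs catalyst, toluene (high dilution), 80 °C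
Reagents that add atoms: none
Why: Ring-closing metathesis of a cis-2,6-dialkenyl cyclohexanone to a bicyclo[3.3.1]nonenone: after loss of the N–O bridge ring A can flip to the chair with both alkenyl arms axial, and closure of the six-membered ring B drains that conformer. The two terminal alkenes react in preference to the internal electron-poor enamide alkene.

Step 21
Reactants: 36 (2E)-N-[(1S,3S,4R,5R,6R)-4,6-bis(TBSO)-1-hydroxy-9-oxobicyclo[3.3.1]non-7-en-3-yl]-7-oxododec-2-enamide
Product: 37 (2E)-N-[(1S,3S,4R,5R,6R)-1,4,6-trihydroxy-9-oxobicyclo[3.3.1]non-7-en-3-yl]-7-oxododec-2-enamide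
Conditions: HF·pyridine, pyridine, THF, 0 °C → rt
Reagents that add atoms: none
Why: Fluoride-mediated desilylation under weakly acidic conditions, which avoids base-induced α-ketol rearrangement. C5 is now a bridgehead, so the two β-hydroxy ketones can neither eliminate nor undergo retro-aldol cleavage.

Step 22
Reactants: 37 (2E)-N-[(1S,3S,4R,5R,6R)-1,4,6-trihydroxy-9-oxobicyclo[3.3.1]non-7-en-3-yl]-7-oxododec-2-enamide
Product: 38 (2E)-N-[(1S,3S,4R,5S,6S,7S,8S)-7,8-epoxy-1,4,6-trihydroxy-9-oxobicyclo[3.3.1]nonan-3-yl]-7-oxododec-2-enamide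
Conditions: VO(acac)2 (cat.), t-BuOOH, CH2Cl2, 0 °C → rt
Reagents that add atoms: tert-butyl hydroperoxide, CC(C)(C)OO
Why: Hydroxyl-directed epoxidation of an allylic alcohol: the vanadium alkoxide of the pseudoaxial C6 hydroxyl (helped by the C1 hydroxyl) delivers the peroxide oxygen to the face it occupies, which is also the open exo face of ring B, so C7 and C8 are set syn to both hydroxyls. The enamide alkene has no directing hydroxyl and is electron-poor, and this reagent does not attack ketones.

## Compound list

1 | dimethyl (R)-malate | COC(=O)[C@H](O)CC(=O)OC | starting material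
2 | methyl (3R)-3,4-dihydroxybutanoate | OC[C@H](O)CC(=O)OC | intermediate
3 | methyl (3R)-3,4-bis(TBSO)butanoate | COC(=O)C[C@@H](O[Si](C)(C)C(C)(C)C)CO[Si](C)(C)C(C)(C)C | intermediate
4 | (3R)-3,4-bis(TBSO)butanoic acid | OC(=O)C[C@@H](O[Si](C)(C)C(C)(C)C)CO[Si](C)(C)C(C)(C)C | intermediate
5 | (4S)-4-benzyloxazolidin-2-one | O=C1OC[C@H](Cc2ccccc2)N1 | starting material
6 | mixed anhydride of 4 with pivalic acid (not isolated) | CC(C)(C)C(=O)OC(=O)C[C@@H](O[Si](C)(C)C(C)(C)C)CO[Si](C)(C)C(C)(C)C | intermediate
7 | (4S)-4-benzyl-3-[(3R)-3,4-bis(TBSO)butanoyl]oxazolidin-2-one | O=C1OC[C@H](Cc2ccccc2)N1C(=O)C[C@@H](O[Si](C)(C)C(C)(C)C)CO[Si](C)(C)C(C)(C)C | intermediate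
8 | acrolein | C=CC=O | starting material
9 | thiophenol | Sc1ccccc1 | starting material
10 | 3-(phenylsulfanyl)propanal | O=CCCSc1ccccc1 | intermediate
11 | dibutylboron (Z)-enolate of 7 (not isolated) | CCCCB(CCCC)O/C(=C\[C@@H](O[Si](C)(C)C(C)(C)C)CO[Si](C)(C)C(C)(C)C)N1C(=O)OC[C@@H]1Cc1ccccc1 | intermediate
12 | (4S)-4-benzyl-3-[(2R,3R)-2-[(1R)-1,2-bis(TBSO)ethyl]-3-hydroxy-5-(phenylsulfanyl)pentanoyl]oxazolidin-2-one | O=C1OC[C@H](Cc2ccccc2)N1C(=O)[C@H]([C@H](O)CCSc1ccccc1)[C@@H](O[Si](C)(C)C(C)(C)C)CO[Si](C)(C)C(C)(C)C | intermediate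
13 | (2R,3R)-2-[(1R)-1,2-bis(TBSO)ethyl]-3-hydroxy-N-methoxy-N-methyl-5-(phenylsulfanyl)pentanamide | CON(C)C(=O)[C@H]([C@H](O)CCSc1ccccc1)[C@@H](O[Si](C)(C)C(C)(C)C)CO[Si](C)(C)C(C)(C)C | intermediate
14 | (2R,3R)-2-[(1R)-1,2-bis(TBSO)ethyl]-3-(TBSO)-N-methoxy-N-methyl-5-(phenylsulfanyl)pentanamide | CON(C)C(=O)[C@H]([C@H](O[Si](C)(C)C(C)(C)C)CCSc1ccccc1)[C@@H](O[Si](C)(C)C(C)(C)C)CO[Si](C)(C)C(C)(C)C | intermediate
15 | 3-bromobut-3-en-1-ol | OCCC(Br)=C | starting material
16 | [(3-bromobut-3-en-1-yl)sulfanyl]benzene | C=C(Br)CCSc1ccccc1 | intermediate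
17 | [4-(phenylsulfanyl)but-1-en-2-yl]lithium (not isolated) | [Li]C(=C)CCSc1ccccc1 | intermediate
18 | (4R,5R)-4-[(1R)-1,2-bis(TBSO)ethyl]-5-(TBSO)-7-(phenylsulfanyl)-2-[2-(phenylsulfanyl)ethyl]hept-1-en-3-one | C=C(CCSc1ccccc1)C(=O)[C@H]([C@H](O[Si](C)(C)C(C)(C)C)CCSc1ccccc1)[C@@H](O[Si](C)(C)C(C)(C)C)CO[Si](C)(C)C(C)(C)C | intermediate
19 | (4R,5R)-5-(TBSO)-4-[(1R)-1-(TBSO)-2-hydroxyethyl]-7-(phenylsulfanyl)-2-[2-(phenylsulfanyl)ethyl]hept-1-en-3-one | C=C(CCSc1ccccc1)C(=O)[C@H]([C@H](O[Si](C)(C)C(C)(C)C)CCSc1ccccc1)[C@@H](O[Si](C)(C)C(C)(C)C)CO | intermediate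
20 | (2R,3R)-2-(TBSO)-3-[(1R)-1-(TBSO)-3-(phenylsulfanyl)propyl]-5-methylidene-4-oxo-7-(phenylsulfanyl)heptanal | C=C(CCSc1ccccc1)C(=O)[C@H]([C@H](O[Si](C)(C)C(C)(C)C)CCSc1ccccc1)[C@@H](O[Si](C)(C)C(C)(C)C)C=O | intermediate
21 | N-(4-methoxybenzyl)hydroxylamine | COc1ccc(CNO)cc1 | starting material
22 | (Z)-N-(4-methoxybenzyl) nitrone of aldehyde 20 (not isolated) | [O-]/[N+](Cc1ccc(OC)cc1)=C\[C@H](O[Si](C)(C)C(C)(C)C)[C@@H]([C@H](O[Si](C)(C)C(C)(C)C)CCSc1ccccc1)C(=O)C(=C)CCSc1ccccc1 | intermediate
23 | (1S,2R,3R,5S)-2-(TBSO)-3-[(1R)-1-(TBSO)-3-(phenylsulfanyl)propyl]-7-(4-methoxybenzyl)-5-[2-(phenylsulfanyl)ethyl]-6-oxa-7-azabicyclo[3.2.1]octan-4-one | COc1ccc(CN2O[C@]3(CCSc4ccccc4)C[C@H]2[C@H](O[Si](C)(C)C(C)(C)C)[C@@H]([C@H](O[Si](C)(C)C(C)(C)C)CCSc2ccccc2)C3=O)cc1 | intermediate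
24 | bis-sulfoxide of 23, mixture at sulfur (not isolated) | COc1ccc(CN2O[C@]3(CCS(=O)c4ccccc4)C[C@H]2[C@H](O[Si](C)(C)C(C)(C)C)[C@@H]([C@H](O[Si](C)(C)C(C)(C)C)CCS(=O)c2ccccc2)C3=O)cc1 | intermediate
25 | (1S,2R,3R,5S)-2-(TBSO)-3-[(1R)-1-(TBSO)prop-2-en-1-yl]-5-ethenyl-7-(4-methoxybenzyl)-6-oxa-7-azabicyclo[3.2.1]octan-4-one | COc1ccc(CN2O[C@]3(C=C)C[C@H]2[C@H](O[Si](C)(C)C(C)(C)C)[C@@H]([C@H](O[Si](C)(C)C(C)(C)C)C=C)C3=O)cc1 | intermediate
26 | (2S,4S,5R,6R)-2-ethenyl-2-hydroxy-4-[(4-methoxybenzyl)amino]-5-(TBSO)-6-[(1R)-1-(TBSO)prop-2-en-1-yl]cyclohexan-1-one | COc1ccc(CN[C@H]2C[C@](O)(C=C)C(=O)[C@H]([C@H](O[Si](C)(C)C(C)(C)C)C=C)[C@H]2O[Si](C)(C)C(C)(C)C)cc1 | intermediate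
27 | (2S,4S,5R,6R)-4-amino-2-ethenyl-2-hydroxy-5-(TBSO)-6-[(1R)-1-(TBSO)prop-2-en-1-yl]cyclohexan-1-one | N[C@H]1C[C@](O)(C=C)C(=O)[C@H]([C@H](O[Si](C)(C)C(C)(C)C)C=C)[C@H]1O[Si](C)(C)C(C)(C)C | intermediate
28 | hex-5-enenitrile | C=CCCCC#N | starting material
29 | pentylmagnesium bromide | CCCCC[Mg]Br | starting material
30 | N-(bromomagnesio) imine of undec-1-en-6-one (not isolated) | CCCCCC(=N[Mg]Br)CCCC=C | intermediate
31 | undec-1-en-6-one | CCCCCC(=O)CCCC=C | intermediate
32 | acrylic acid | C=CC(=O)O | starting material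
33 | (2E)-7-oxododec-2-enoic acid | CCCCCC(=O)CCC/C=C/C(=O)O | intermediate
34 | benzotriazol-1-yl (2E)-7-oxododec-2-enoate (not isolated) | CCCCCC(=O)CCC/C=C/C(=O)On1nnc2ccccc12 | intermediate
35 | (2E)-N-[(1S,2R,3R,5S)-2-(TBSO)-3-[(1R)-1-(TBSO)prop-2-en-1-yl]-5-ethenyl-5-hydroxy-4-oxocyclohexyl]-7-oxododec-2-enamide | CCCCCC(=O)CCC/C=C/C(=O)N[C@H]1C[C@](O)(C=C)C(=O)[C@H]([C@H](O[Si](C)(C)C(C)(C)C)C=C)[C@H]1O[Si](C)(C)C(C)(C)C | intermediate
36 | (2E)-N-[(1S,3S,4R,5R,6R)-4,6-bis(TBSO)-1-hydroxy-9-oxobicyclo[3.3.1]non-7-en-3-yl]-7-oxododec-2-enamide | CCCCCC(=O)CCC/C=C/C(=O)N[C@H]1C[C@@]2(O)C(=O)[C@H]([C@H](O[Si](C)(C)C(C)(C)C)C=C2)[C@H]1O[Si](C)(C)C(C)(C)C | intermediate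
37 | (2E)-N-[(1S,3S,4R,5R,6R)-1,4,6-trihydroxy-9-oxobicyclo[3.3.1]non-7-en-3-yl]-7-oxododec-2-enamide | CCCCCC(=O)CCC/C=C/C(=O)N[C@H]1C[C@@]2(O)C(=O)[C@H]([C@H](O)C=C2)[C@H]1O | intermediate
38 | (2E)-N-[(1S,3S,4R,5S,6S,7S,8S)-7,8-epoxy-1,4,6-trihydroxy-9-oxobicyclo[3.3.1]nonan-3-yl]-7-oxododec-2-enamide | CCCCCC(=O)CCC/C=C/C(=O)N[C@H]1C[C@@]2(O)C(=O)[C@H]([C@H](O)[C@@H]3O[C@@H]32)[C@H]1O | target

## Step count and least certain steps

Total step count: 22 (steps 5, 9, 17 and 18 are side-branch steps).
Longest linear sequence: 18 steps from 1 (steps 1–4, 6–8, 10–16, 19–22).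

**Step 13 (key step).** The most likely failure is closure in the fused sense, with the nitrone carbon bonding to C1 to give a cyclopentanone, because the carbonyl in the tether changes the geometry of the usual bridged transition state. A second risk is conjugate addition of 21 to the enone before condensation. Poor facial selectivity is less likely, since the wrong face needs two axial groups. The fallback removes the carbonyl conjugation, so that the dipolarophile is a plain 1,1-disubstituted alkene, the substrate class for which bridged closure is documented. It sets out from enone 18. 1,2-Reduction (NaBH4, CeCl3, MeOH, −40 °C) gives the allylic alcohol F1 as both C9 epimers, and acetylation gives the acetate F2. Selective removal of the primary TBS group (HF·pyridine, pyridine) gives the primary alcohol F3, and DMP oxidation gives the aldehyde F4. Condensation with 21 gives the nitrone F5, which is heated in toluene without isolation to the bridged cycloadduct acetate F6. Methanolysis (K2CO3, MeOH) gives the carbinol F7, and DMP oxidation of F7 returns to 23.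

**Step 10.** The amide carbonyl is flanked by two silyloxy-bearing branches, so addition may be slow and deprotonation at C5 with β-elimination of a silyloxy group may take over. The transamination of step 7 carries a related risk of attack at the ring carbonyl of the auxiliary. The fallback avoids both by using an aldehyde as electrophile. It sets out from aldol 12. Silylation (TBSOTf, 2,6-lutidine) gives the imide silyl ether F8, and reductive removal of the auxiliary (LiBH4, THF/MeOH) gives the primary alcohol F9. DMP oxidation gives the aldehyde F10, and addition of 17 at −78 °C gives the allylic alcohol F1, the same compound as in the fallback above. DMP oxidation of F1 returns to 18.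

**Step 15.** Electron transfer to the ketone could expel the allylic α-oxygen at C1 (C–O instead of N–O cleavage), or the ketol could be reduced further. The fallback changes the mechanism from outer-sphere electron transfer to insertion: Mo(CO)6 (zerovalent molybdenum) in MeCN/H2O at 80 °C inserts into the N–O bond and does not reduce α-oxygenated ketones. It leads from 25 directly to 26 and makes no new compound.

**Step 16.** Tetravalent cerium may cleave the α-ketol oxidatively or oxidise the freed amine further, and the acidic medium may loosen a silyl ether. The fallback is a two-electron dehydrogenation and hydrolysis that avoids aqueous cerium. It sets out from 26: IBX in DMSO at rt gives the conjugated N-(4-methoxybenzylidene) imine F11, and hydrolysis with aqueous citric acid in THF returns to 27.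

**Step 20.** The diene may stay in the chair with both alkenyl arms equatorial, so that ring closure is slow and intermolecular metathesis or reaction at the enamide alkene takes over. The fallback changes the substrate so that the reactive conformer costs less. It sets out from 35: desilylation (HF·pyridine, pyridine, THF) gives the triol diene F12, whose hydroxyls are smaller than silyl ethers and whose free allylic hydroxyl speeds up metathesis. Ring closure of F12 under the conditions of step 20 gives 37 directly, and 36 is bypassed.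

**Step 22.** The secondary allylic alcohol may be oxidised to the enone, or the ketol may be degraded, before the alkene is epoxidised. The fallback epoxidises while C6 is still protected. It sets out from 36: VO(acac)2 and t-BuOOH, directed by the tertiary C1 hydroxyl alone and by the exo face, give the epoxide bis-silyl ether F13. Buffered fluoride (Bu4NF with AcOH, THF) then removes both silyl groups and gives 38.

## Further compounds

F1 | step 13 | (4R,5R)-4-[(1R)-1,2-bis(TBSO)ethyl]-5-(TBSO)-7-(phenylsulfanyl)-2-[2-(phenylsulfanyl)ethyl]hept-1-en-3-ol, both C3 epimers | C=C(CCSc1ccccc1)C(O)[C@H]([C@H](O[Si](C)(C)C(C)(C)C)CCSc1ccccc1)[C@@H](O[Si](C)(C)C(C)(C)C)CO[Si](C)(C)C(C)(C)C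
F2 | step 13 | acetate of F1 | C=C(CCSc1ccccc1)C(OC(C)=O)[C@H]([C@H](O[Si](C)(C)C(C)(C)C)CCSc1ccccc1)[C@@H](O[Si](C)(C)C(C)(C)C)CO[Si](C)(C)C(C)(C)C
F3 | step 13 | primary alcohol from F2 (primary TBS removed) | C=C(CCSc1ccccc1)C(OC(C)=O)[C@H]([C@H](O[Si](C)(C)C(C)(C)C)CCSc1ccccc1)[C@@H](O[Si](C)(C)C(C)(C)C)CO
F4 | step 13 | aldehyde from F3 | C=C(CCSc1ccccc1)C(OC(C)=O)[C@H]([C@H](O[Si](C)(C)C(C)(C)C)CCSc1ccccc1)[C@@H](O[Si](C)(C)C(C)(C)C)C=O
F5 | step 13 | (Z)-N-(4-methoxybenzyl) nitrone of F4 (not isolated) | [O-]/[N+](Cc1ccc(OC)cc1)=C\[C@H](O[Si](C)(C)C(C)(C)C)[C@@H]([C@H](O[Si](C)(C)C(C)(C)C)CCSc1ccccc1)C(OC(C)=O)C(=C)CCSc1ccccc1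
F6 | step 13 | bridged cycloadduct with acetoxy group at C9 (4-acetoxy analogue of 23) | COc1ccc(CN2O[C@]3(CCSc4ccccc4)C[C@H]2[C@H](O[Si](C)(C)C(C)(C)C)[C@@H]([C@H](O[Si](C)(C)C(C)(C)C)CCSc2ccccc2)C3OC(C)=O)cc1
F7 | step 13 | bridged cycloadduct with hydroxyl at C9 (4-hydroxy analogue of 23) | COc1ccc(CN2O[C@]3(CCSc4ccccc4)C[C@H]2[C@H](O[Si](C)(C)C(C)(C)C)[C@@H]([C@H](O[Si](C)(C)C(C)(C)C)CCSc2ccccc2)C3O)cc1
F8 | step 10 | (4S)-4-benzyl-3-[(2R,3R)-2-[(1R)-1,2-bis(TBSO)ethyl]-3-(TBSO)-5-(phenylsulfanyl)pentanoyl]oxazolidin-2-one | O=C1OC[C@H](Cc2ccccc2)N1C(=O)[C@H]([C@H](O[Si](C)(C)C(C)(C)C)CCSc1ccccc1)[C@@H](O[Si](C)(C)C(C)(C)C)CO[Si](C)(C)C(C)(C)C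
F9 | step 10 | primary alcohol from reduction of F8, 2-[(1R)-1,2-bis(TBSO)ethyl]-3-(TBSO)-5-(phenylsulfanyl)pentan-1-ol | OC[C@H]([C@H](O[Si](C)(C)C(C)(C)C)CCSc1ccccc1)[C@@H](O[Si](C)(C)C(C)(C)C)CO[Si](C)(C)C(C)(C)C
F10 | step 10 | aldehyde from F9, 2-[(1R)-1,2-bis(TBSO)ethyl]-3-(TBSO)-5-(phenylsulfanyl)pentanal | O=C[C@H]([C@H](O[Si](C)(C)C(C)(C)C)CCSc1ccccc1)[C@@H](O[Si](C)(C)C(C)(C)C)CO[Si](C)(C)C(C)(C)C
F0 | step 15 | none | none
F11 | step 16 | (E)-N-(4-methoxybenzylidene) imine of amine 27 | COc1ccc(/C=N/[C@H]2C[C@](O)(C=C)C(=O)[C@H]([C@H](O[Si](C)(C)C(C)(C)C)C=C)[C@H]2O[Si](C)(C)C(C)(C)C)cc1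
F12 | step 20 | (2E)-N-[(1S,2R,3R,5S)-5-ethenyl-2,5-dihydroxy-3-[(1R)-1-hydroxyprop-2-en-1-yl]-4-oxocyclohexyl]-7-oxododec-2-enamide | CCCCCC(=O)CCC/C=C/C(=O)N[C@H]1C[C@](O)(C=C)C(=O)[C@H]([C@H](O)C=C)[C@H]1O
F13 | step 22 | 4,6-bis-TBS ether of the target | CCCCCC(=O)CCC/C=C/C(=O)N[C@H]1C[C@@]2(O)C(=O)[C@H]([C@H](O[Si](C)(C)C(C)(C)C)[C@@H]3O[C@@H]32)[C@H]1O[Si](C)(C)C(C)(C)C
A1 | alternative 1 | open-chain methyl ketone with C4 aldehyde and C6 epoxy aldehyde arms on C1 | CC(=O)[C@](O[Si](CC)(CC)CC)(C[C@H](NC(=O)OC(C)(C)C)C=O)[C@H]1O[C@H]1C=O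
A2 | alternative 1 | bicyclic core with free C4 and C6 carbinols, N-Boc, C1 triethylsilyl ether | CC(C)(C)OC(=O)N[C@H]1C[C@@]2(O[Si](CC)(CC)CC)C(=O)[C@H]([C@H](O)[C@@H]3O[C@@H]32)[C@H]1O
A3 | alternative 2 | methyl 4-C-allyl-2,3-anhydro-6-deoxyhex-5-enopyranoside (anomeric configuration immaterial) | CO[C@H]1OC(=C)[C@](O)(CC=C)[C@H]2O[C@@H]12
A4 | alternative 2 | 2-allyl-3,4-epoxy-2,5-dihydroxycyclohexanone | C=CC[C@@]1(O)C(=O)C[C@H](O)[C@@H]2O[C@@H]21
A5 | alternative 3 | N-Boc 3-allyl-3-(TBSO)pyrrolidin-2-one bearing the C4 silyloxy ester side chain at C5 | CC(C)(C)OC(=O)N1[C@@H](C[C@@](CC=C)(O[Si](C)(C)C(C)(C)C)C1=O)[C@H](O[Si](C)(C)C(C)(C)C)CC(=O)OC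
A6 | alternative 3 | ring A β-keto ester with allyl on C1 and ester carbon as C6 | CC(C)(C)OC(=O)N[C@H]1C[C@@](CC=C)(O[Si](C)(C)C(C)(C)C)C(=O)[C@H](C(=O)OC)[C@H]1O[Si](C)(C)C(C)(C)C
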